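**Retrosynthetic overview**
- The hydroxyquinone is unmasked last by Teuber oxidation of a 2-alkyl-4-chloro-5-methylresorcinol at its only free ring position.
- The C3–C4 bond of the side chain and the 4S carbinol come from an alkenylzinc (hydrozirconation of an aryl-substituted but-2-yne) adding to a keto-aldehyde; syn-hydrometalation fixes the E-alkene.
- The trimethylcyclohexanone comes from a one-carbon (ethylidene) ring expansion of a 2-allyl-2,3-dimethylcyclopentanone in which the quaternary carbon migrates; the allyl group is then cut to CH2CHO.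
- The cyclopentanone comes from a Pauson–Khand enone by conjugate methylation and enolate methylation (methyl introduced last, so allyl ends cis to the ring methyl).
- The arene comes from a Michael–Claisen cyclohexane-1,3-dione, C-2 butynylation, dehydrogenation and chlorination. Ring order: cyclopentenone, then cyclohexanone by expansion; cyclohexanedione, then arene, then quinone.

Assumption: all numbered starting materials, ligands and reagents are purchased; selectivities are estimates from analogy and have not been run.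

**Step 1**
Reactants: 1 pent-1-en-4-yne; 2 ethene
Product: 4 2-(prop-2-en-1-yl)cyclopent-2-en-1-one, via cobalt alkyne complex 3 (not isolated)
Conditions: Co2(CO)8 (1.05 equiv), CH2Cl2, rt; then ethene (30 bar), Me3NO·2H2O (6 equiv), toluene/MeOH, 40 °C
Reagents that add atoms: dicobalt octacarbonyl, Co2(CO)8 (supplies CO), O=C=[Co](=C=O)(=C=O)(=C=O)[Co](=C=O)(=C=O)(=C=O)=C=O
Why: Pauson–Khand [2+2+1] cycloaddition of the cobalt-complexed terminal alkyne with ethene and CO places the alkyne substituent next to the carbonyl, and no stereocentre is formed.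

**Step 2**
Reactants: 4 2-(prop-2-en-1-yl)cyclopent-2-en-1-one
Product: 6 (2S,3S)-2,3-dimethyl-2-(prop-2-en-1-yl)cyclopentan-1-one, via magnesium enolate 5 (not isolated)
Conditions: Cu(OTf)2 (3 mol%), chiral hydroxyalkyl imidazolinium salt (NHC precursor, 4 mol%; enantiomer giving Si-face attack at C-3), MeMgBr (1.3 equiv), Et2O, −30 °C; then MeI (5 equiv), DMPU, −30 °C to rt
Reagents that add atoms: methylmagnesium bromide, C[Mg]Br; iodomethane, CI
Why: Copper-catalysed asymmetric conjugate addition puts methyl on the Si face of C-3 under ligand control, and the regiodefined magnesium enolate is then C-methylated anti to that methyl, so allyl ends cis to it (2S,3S).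

**Step 3**
Reactants: 6 (2S,3S)-2,3-dimethyl-2-(prop-2-en-1-yl)cyclopentan-1-one
Product: 10 (2S,3S,4S)-2,3,4-trimethyl-3-(prop-2-en-1-yl)cyclohexan-1-one, via dibromo alkoxide 7 (not isolated), via oxido carbenoid 8 (not isolated), via lithium enolate 9 (not isolated)
Conditions: CH3CHBr2, LiN(iPr)2, THF/Et2O, −100 °C; add 6; n-BuLi (1.1 equiv), −100 to −40 °C; pivalic acid, −78 °C
Reagents that add atoms: 1,1-dibromoethane, CC(Br)Br
Why: Proposed new method: LiCBr2CH3 adds to the ketone and Br/Li exchange gives a β-oxido ethylidene carbenoid whose oxyanion-driven 1,2-shift should move the more electron-rich quaternary C-2 (with retention) onto the carbenoid carbon with loss of LiBr, enlarging the ring and leaving a regiodefined tetrasubstituted lithium enolate that pivalic acid protonates anti to the pseudoaxial allyl group and the C-4 methyl to set C-2 as S; the closest known reaction type is the β-oxido carbenoid (dibromomethyllithium) ring enlargement of simple cycloalkanones, not yet shown with a secondary carbenoid, a migrating quaternary stereocentre or stereocontrolled enolate protonation.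

**Step 4**
Reactants: 10 (2S,3S,4S)-2,3,4-trimethyl-3-(prop-2-en-1-yl)cyclohexan-1-one
Product: 12 2-[(1S,2S,6S)-1,2,6-trimethyl-3-oxocyclohexyl]acetaldehyde, via ozonide 11 (not isolated)
Conditions: O3, CH2Cl2, −78 °C; then PPh3, −78 °C to rt
Reagents that add atoms: ozone, [O-][O+]=O
Why: Ozonolysis with reductive work-up cleaves the only alkene to the aldehyde under neutral conditions that leave the epimerisable C-2 centre untouched.

**Step 5**
Reactants: 13 methyl 3-oxobutanoate; 14 methyl (2E)-but-2-enoate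
Product: 16 5-methylcyclohexane-1,3-dione, via cyclic keto ester 15 (not isolated)
Conditions: NaOMe, MeOH, reflux; aq. NaOH, reflux; HCl, 90 °C
Reagents that add atoms: none
Why: Michael addition of the acetoacetate anion to the crotonate, Dieckmann-type Claisen ring closure, saponification and decarboxylation is the classical cyclohexane-1,3-dione synthesis, and the product is achiral.

**Step 6**
Reactants: 16 5-methylcyclohexane-1,3-dione; 17 1-bromobut-2-yne
Product: 18 2-(but-2-yn-1-yl)-5-methylcyclohexane-1,3-dione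
Conditions: KOH (1.0 equiv), H2O, rt to 50 °C
Reagents that add atoms: none
Why: C-Alkylation of the dione monoanion at C-2 with a propargylic bromide in water (Stetter conditions) fixes the side chain between the two future phenol oxygens, which a resorcinol itself would not do selectively.

**Step 7**
Reactants: 18 2-(but-2-yn-1-yl)-5-methylcyclohexane-1,3-dione
Product: 21 2-(but-2-yn-1-yl)-5-methylbenzene-1,3-diol, via bis(silyl) dienol ether 19 (not isolated), via bis(silyl) aryl ether 20 (not isolated)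
Conditions: Me3SiOTf (2.4 equiv), Et3N (3 equiv), CH2Cl2, 0 °C; evaporate, pentane filtration; DDQ (1.1 equiv), 2,4,6-collidine, benzene, rt; 1 M HCl, THF
Reagents that add atoms: none
Why: Double enol silylation gives a 1,3-bis(silyloxy)diene that DDQ dehydrogenates by hydride abstraction and proton loss (Fleming–Paterson-type oxidation) to the arene, and the halogen-free conditions avoid cyclisation of the enol oxygens onto the alkyne.

**Step 8**
Reactants: 21 2-(but-2-yn-1-yl)-5-methylbenzene-1,3-diol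
Product: 22 2-(but-2-yn-1-yl)-4-chloro-5-methylbenzene-1,3-diol
Conditions: SO2Cl2 (1.0 equiv), Et2O, 0 °C
Reagents that add atoms: sulfuryl chloride, O=S(=O)(Cl)Cl
Why: Electrophilic aromatic chlorination of the resorcinol, whose two open positions are equivalent and whose C-2 is blocked, so one equivalent gives a single monochloride.

**Step 9**
Reactants: 22 2-(but-2-yn-1-yl)-4-chloro-5-methylbenzene-1,3-diol; 12 2-[(1S,2S,6S)-1,2,6-trimethyl-3-oxocyclohexyl]acetaldehyde
Product: 27 4-chloro-2-{(2E,4S)-4-hydroxy-3-methyl-5-[(1S,2S,6S)-1,2,6-trimethyl-3-oxocyclohexyl]pent-2-en-1-yl}-5-methylbenzene-1,3-diol, via bis(silyl) ether 23 (not isolated), via alkenylzirconocene 24 (not isolated), via alkenylzinc 25 (not isolated), via zinc alkoxide 26 (not isolated)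
Conditions: 22 (1.5 equiv), (Me3Si)2NH, cat. Me3SiCl, 60 °C, evaporate; Cp2Zr(H)Cl (1.15 equiv per alkyne), CH2Cl2, 40 °C; toluene, ZnMe2, −65 °C; 2-[1-(dimethylamino)ethyl]benzenethiol (10 mol%, enantiomer giving Re-face addition), 12 (1.0 equiv), −30 °C; aq. NH4Cl, then citric acid, MeOH
Reagents that add atoms: none
Why: Transient silylation masks the phenols, syn-hydrozirconation (equilibrated so that Zr sits on the methyl-bearing carbon) fixes the E-alkene, and Zr-to-Zn transmetalation with amino-thiol-catalysed alkenylzinc addition to the Re face of the aldehyde, chemoselective over the ketone, sets the 4S carbinol.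

**Step 10**
Reactants: 27 4-chloro-2-{(2E,4S)-4-hydroxy-3-methyl-5-[(1S,2S,6S)-1,2,6-trimethyl-3-oxocyclohexyl]pent-2-en-1-yl}-5-methylbenzene-1,3-diol
Product: 28 5-chloro-2-hydroxy-3-{(2E,4S)-4-hydroxy-3-methyl-5-[(1S,2S,6S)-1,2,6-trimethyl-3-oxocyclohexyl]pent-2-en-1-yl}-6-methylcyclohexa-2,5-diene-1,4-dione
Conditions: K2[ON(SO3)2] (2.5 equiv), KH2PO4, acetone/H2O, 0 °C to rt
Reagents that add atoms: potassium nitrosodisulfonate, K2[ON(SO3)2], [K+].[K+].[O-]S(=O)(=O)N([O])S(=O)(=O)[O-]
Why: Teuber oxidation at the only free ring position, para to one hydroxyl, gives the 2-hydroxy-1,4-benzoquinone without touching the allylic alcohol, the alkene or the ketone.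

**Compound list**
1 | pent-1-en-4-yne | C#CCC=C | starting material
2 | ethene | C=C | starting material
3 | hexacarbonyl[μ-(pent-1-en-4-yne)]dicobalt, Co2(CO)6(C5H6) | C=CCC12C3[Co]1(=C=O)(=C=O)(=C=O)[Co]23(=C=O)(=C=O)=C=O | intermediate
4 | 2-(prop-2-en-1-yl)cyclopent-2-en-1-one | O=C1CCC=C1CC=C | intermediate
5 | bromomagnesium (3S)-3-methyl-2-(prop-2-en-1-yl)cyclopent-1-en-1-olate | C=CCC1=C(O[Mg]Br)CC[C@@H]1C | intermediate
6 | (2S,3S)-2,3-dimethyl-2-(prop-2-en-1-yl)cyclopentan-1-one | C=CC[C@]1(C)C(=O)CC[C@@H]1C | intermediate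
7 | lithium (2S,3S)-1-(1,1-dibromoethyl)-2,3-dimethyl-2-(prop-2-en-1-yl)cyclopentan-1-olate (C-1 epimers) | C=CC[C@]1(C)C(O[Li])(C(C)(Br)Br)CC[C@@H]1C | intermediate
8 | lithium (2S,3S)-1-(1-bromo-1-lithioethyl)-2,3-dimethyl-2-(prop-2-en-1-yl)cyclopentan-1-olate | C=CC[C@]1(C)C(O[Li])(C(C)(Br)[Li])CC[C@@H]1C | intermediate
9 | lithium (3S,4S)-2,3,4-trimethyl-3-(prop-2-en-1-yl)cyclohex-1-en-1-olate | C=CC[C@]1(C)C(C)=C(O[Li])CC[C@@H]1C | intermediate
10 | (2S,3S,4S)-2,3,4-trimethyl-3-(prop-2-en-1-yl)cyclohexan-1-one | C=CC[C@]1(C)[C@H](C)C(=O)CC[C@@H]1C | intermediate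
11 | (2S,3S,4S)-2,3,4-trimethyl-3-[(1,2,4-trioxolan-3-yl)methyl]cyclohexan-1-one | C1OC(C[C@]2(C)[C@H](C)C(=O)CC[C@@H]2C)OO1 | intermediate
12 | 2-[(1S,2S,6S)-1,2,6-trimethyl-3-oxocyclohexyl]acetaldehyde | O=CC[C@]1(C)[C@H](C)C(=O)CC[C@@H]1C | intermediate
13 | methyl 3-oxobutanoate | CC(=O)CC(=O)OC | starting material
14 | methyl (2E)-but-2-enoate | C/C=C/C(=O)OC | starting material
15 | methyl 2-methyl-4,6-dioxocyclohexane-1-carboxylate (racemic, present as its sodium enolate) | COC(=O)C1C(C)CC(=O)CC1=O | intermediate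
16 | 5-methylcyclohexane-1,3-dione | CC1CC(=O)CC(=O)C1 | intermediate
17 | 1-bromobut-2-yne | CC#CCBr | starting material
18 | 2-(but-2-yn-1-yl)-5-methylcyclohexane-1,3-dione | CC#CCC1C(=O)CC(C)CC1=O | intermediate
19 | {[2-(but-2-yn-1-yl)-5-methylcyclohexa-1,3-diene-1,3-diyl]bis(oxy)}bis(trimethylsilane) (racemic) | CC#CCC1=C(O[Si](C)(C)C)CC(C)C=C1O[Si](C)(C)C | intermediate
20 | {[2-(but-2-yn-1-yl)-5-methyl-1,3-phenylene]bis(oxy)}bis(trimethylsilane) | CC#CCc1c(O[Si](C)(C)C)cc(C)cc1O[Si](C)(C)C | intermediate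
21 | 2-(but-2-yn-1-yl)-5-methylbenzene-1,3-diol | CC#CCc1c(O)cc(C)cc1O | intermediate
22 | 2-(but-2-yn-1-yl)-4-chloro-5-methylbenzene-1,3-diol | CC#CCc1c(O)cc(C)c(Cl)c1O | intermediate
23 | {[2-(but-2-yn-1-yl)-4-chloro-5-methyl-1,3-phenylene]bis(oxy)}bis(trimethylsilane) | CC#CCc1c(O[Si](C)(C)C)cc(C)c(Cl)c1O[Si](C)(C)C | intermediate
24 | chloro{(2E)-4-[3-chloro-4-methyl-2,6-bis(trimethylsilyloxy)phenyl]but-2-en-2-yl}bis(cyclopentadienyl)zirconium | C/C(=C\Cc1c(O[Si](C)(C)C)cc(C)c(Cl)c1O[Si](C)(C)C)[Zr](Cl)(C1C=CC=C1)C1C=CC=C1 | intermediate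
25 | {(2E)-4-[3-chloro-4-methyl-2,6-bis(trimethylsilyloxy)phenyl]but-2-en-2-yl}(methyl)zinc | C/C(=C\Cc1c(O[Si](C)(C)C)cc(C)c(Cl)c1O[Si](C)(C)C)[Zn]C | intermediate
26 | methylzinc (2S,3E)-5-[3-chloro-4-methyl-2,6-bis(trimethylsilyloxy)phenyl]-3-methyl-1-[(1S,2S,6S)-1,2,6-trimethyl-3-oxocyclohexyl]pent-3-en-2-olate | Cc1cc(O[Si](C)(C)C)c(C/C=C(\C)[C@@H](O[Zn]C)C[C@]2(C)[C@H](C)C(=O)CC[C@@H]2C)c(O[Si](C)(C)C)c1Cl | intermediate
27 | 4-chloro-2-{(2E,4S)-4-hydroxy-3-methyl-5-[(1S,2S,6S)-1,2,6-trimethyl-3-oxocyclohexyl]pent-2-en-1-yl}-5-methylbenzene-1,3-diol | Cc1cc(O)c(C/C=C(\C)[C@@H](O)C[C@]2(C)[C@H](C)C(=O)CC[C@@H]2C)c(O)c1Cl | intermediate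
28 | 5-chloro-2-hydroxy-3-{(2E,4S)-4-hydroxy-3-methyl-5-[(1S,2S,6S)-1,2,6-trimethyl-3-oxocyclohexyl]pent-2-en-1-yl}-6-methylcyclohexa-2,5-diene-1,4-dione | CC1=C(Cl)C(=O)C(C/C=C(\C)[C@@H](O)C[C@]2(C)[C@H](C)C(=O)CC[C@@H]2C)=C(O)C1=O | target

**Step count**
Total steps: 10. Longest linear sequence: 6 (steps 1–4, 9, 10; the arene branch, steps 5–8, 9, 10, is equally long).

**Three steps most likely to fail**

Step 3, the proposed new ring expansion. The carbenoid may fail to add to the hindered ketone, the CH2 carbon may migrate instead, or protonation may be unselective. The fallback is the known selenium-based ring enlargement, which sets out from 6 and returns at 10. 1-(Methylselanyl)ethyllithium (from 1,1-bis(methylselanyl)ethane and n-BuLi, THF, −78 °C) is added to 6 to give (2S,3S)-2,3-dimethyl-1-[1-(methylselanyl)ethyl]-2-(prop-2-en-1-yl)cyclopentan-1-ol F1, which is isolated. AgBF4 on Al2O3 in CH2Cl2 then removes the selenium group with pinacol-type migration of the more substituted ring carbon. This gives 10 together with its C-2 epimer (2R,3S,4S)-2,3,4-trimethyl-3-(prop-2-en-1-yl)cyclohexan-1-one F2, which is equilibrated with NaOMe in MeOH, separated and recycled.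

Step 2, where the enantioselectivity of methyl addition to an α-substituted cyclopentenone and the trapping of the magnesium enolate are both uncertain. The fallback replaces catalyst control by a reagent-controlled reduction and a directed cyclopropanation; it sets out from 4 and returns at 6. Reduction of 4 with BH3·SMe2 and the appropriate 2-methyl-CBS-oxazaborolidine enantiomer gives (1R)-2-(prop-2-en-1-yl)cyclopent-2-en-1-ol F3. Hydroxyl-directed cyclopropanation (ZnEt2, CH2I2) gives (1S,2R,5R)-1-(prop-2-en-1-yl)bicyclo[3.1.0]hexan-2-ol F4. Dess–Martin oxidation gives (1S,5R)-1-(prop-2-en-1-yl)bicyclo[3.1.0]hexan-2-one F5. Li in NH3 cleaves the external cyclopropane bond to lithium (3S)-3-methyl-2-(prop-2-en-1-yl)cyclopent-1-en-1-olate F6, and MeI added to the same flask methylates it anti to the ring methyl to give 6.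

Step 9, where the hydrozirconation regiochemistry, the enantioselectivity in the presence of zirconium by-products and the sensitive keto-aldehyde are the concerns. The fallback isolates a vinyl iodide and uses organochromium chemistry; it sets out from 22 (through 23 and 24) and returns at 27. Intermediate 24 is quenched with I2 to give {[4-chloro-2-[(2E)-3-iodobut-2-en-1-yl]-5-methyl-1,3-phenylene]bis(oxy)}bis(trimethylsilane) F7. Acidic work-up gives 4-chloro-2-[(2E)-3-iodobut-2-en-1-yl]-5-methylbenzene-1,3-diol F8, which is freed of its regioisomer by chromatography. An asymmetric Nozaki–Hiyama–Kishi coupling of F8 with 12 (CrCl2, catalytic NiCl2, chiral oxazoline–sulfonamide ligand, Et3N, THF/MeCN) then gives 27.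

**Further compounds**
F1 | step 3 | (2S,3S)-2,3-dimethyl-1-[1-(methylselanyl)ethyl]-2-(prop-2-en-1-yl)cyclopentan-1-ol | C=CC[C@]1(C)C(O)(C(C)[Se]C)CC[C@@H]1C
F2 | step 3 | (2R,3S,4S)-2,3,4-trimethyl-3-(prop-2-en-1-yl)cyclohexan-1-one | C=CC[C@]1(C)[C@@H](C)C(=O)CC[C@@H]1C
F3 | step 2 | (1R)-2-(prop-2-en-1-yl)cyclopent-2-en-1-ol | O[C@@H]1CCC=C1CC=C
F4 | step 2 | (1S,2R,5R)-1-(prop-2-en-1-yl)bicyclo[3.1.0]hexan-2-ol | C=CC[C@@]12[C@H](O)CC[C@@H]1C2
F5 | step 2 | (1S,5R)-1-(prop-2-en-1-yl)bicyclo[3.1.0]hexan-2-one | C=CC[C@@]12C(=O)CC[C@@H]1C2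
F6 | step 2 | lithium (3S)-3-methyl-2-(prop-2-en-1-yl)cyclopent-1-en-1-olate | C=CCC1=C(O[Li])CC[C@@H]1C
F7 | step 9 | {[4-chloro-2-[(2E)-3-iodobut-2-en-1-yl]-5-methyl-1,3-phenylene]bis(oxy)}bis(trimethylsilane) | C/C(I)=C\Cc1c(O[Si](C)(C)C)cc(C)c(Cl)c1O[Si](C)(C)C
F8 | step 9 | 4-chloro-2-[(2E)-3-iodobut-2-en-1-yl]-5-methylbenzene-1,3-diol | C/C(I)=C\Cc1c(O)cc(C)c(Cl)c1O
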